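**Time first.** Each flask stops at 2.0 min, so we want to know how far the exchange has travelled by then, not where it would come to rest.

| setting | spring | summer | dawn | red | teal | violet |
|---|---|---|---|---|---|---|
| starting complex | 20 mM | 20 mM | 20 mM | 20 mM | 20 mM | 20 mM |
| incoming ligand | 20 mM | 41 mM | 57 mM | 24.0 mM | 50.0 mM | 80.0 mM |
| leaving ligand | 20 mM | 20 mM | 20 mM | 20.0 mM | 20.0 mM | 20.0 mM |
| capture agent | 2 mM | 2 mM | 2 mM | 2.00 mM | 2.00 mM | 2.00 mM |
| remark | run made earlier | run made earlier | run made earlier |  |  |  |
| time |  |  |  | 2.0 min | 2.0 min | 2.0 min |

| run | time / s | complex with one exchanged / % | complex with two exchanged / % |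
|---|---|---|---|
| spring | 20.0 | 13 | 2 |
| spring | 40.0 | 16 | 0 |
| spring | 60.0 | 18 | 3 |
| spring | 80.0 | 24 | 0 |
| summer | 20.0 | 16 | 0 |
| summer | 40.0 | 27 | 6 |
| summer | 60.0 | 30 | 14 |
| summer | 80.0 | 32 | 14 |
| dawn | 10.0 | 14 | 1 |
| dawn | 15.0 | 19 | 4 |
| dawn | 40.0 | 32 | 10 |
| dawn | 80.0 | 34 | 16 |

(each reading ± 2 percentage points)

- what may be going on: leaving ligand + complex with two exchanged -> side product; starting complex + incoming ligand -> leaving ligand + complex with one exchanged; complex with two exchanged -> over-reaction product; complex with one exchanged + incoming ligand -> leaving ligand + complex with two exchanged; complex with one exchanged + capture agent -> trapped intermediate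

- amount of complex with one exchanged at the end, in percent of the starting complex charged, for each flask in turn (red, teal, violet)

**Bench rule.** Early in dawn, at 15.0 s, the readings show 23.0 % of the starting complex exchanged. Taking the ligand as constant (the pseudo-first-order habit), this reads as a first-exchange constant k of 0.306 M⁻¹ s⁻¹. The starting complex left is then exp(−E), where E = k·X·t and X is the incoming ligand. We assume the second exchange is equally fast, so the complex with one exchanged is E·exp(−E). That peaks at E equal to one, at 36.8 %, and dawn's last reading is 34 %. With X at its charge, E is 0.880 in red, 1.83 in teal and 2.93 in violet.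

**The border.** Each complex can take two ligands, so we compare the possible demand with the charge. The ratio 2·cM/cX, with cM the complex charged and cX the ligand charged, is 1.67 in red, 0.800 in teal and 0.500 in violet. These are too large for a constant X.

**The mean.** We therefore replace X by its mean: the charge minus half of what the first-pass composition consumed. This gives the exposure E, k times mean ligand times time, as 0.585 in red, 1.33 in teal and 2.30 in violet. A second pass moves teal to 1.42. Our row is 32.6 %, 35.2 % and 23.1 %. We left out the capture agent, charged at 10.0 % of the complex, and we expect the row to read high.

**The forecast.** The forecast gives 24 %, 33 % and 34 %, on these grounds: “I treat the flasks as near equilibrium”. We part from it at red, where our row stands higher, and at violet, where our row turns down and stands lower.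

**The result.** The flasks give 28.6 %, 31.2 % and 21.5 %.

    leaving ligand + complex with two exchanged → side product (k = 0.238 M⁻¹ s⁻¹)
    starting complex + incoming ligand → leaving ligand + complex with one exchanged (k = 0.317 M⁻¹ s⁻¹)
    complex with two exchanged → over-reaction product (k = 0.00491 s⁻¹)
    complex with one exchanged + incoming ligand → leaving ligand + complex with two exchanged (k = 0.301 M⁻¹ s⁻¹)
    complex with one exchanged + capture agent → trapped intermediate (k = 3.07 M⁻¹ s⁻¹)

**Read back.** Exposure read from the starting complex remaining, ln(1/M), is 1.40 in teal, beside our 1.33. In violet it is 2.32, beside our 2.30, so violet stands well past the peak. Teal's 31.2 % comes from the time allowed and, in part, from the capture agent running short, with 13 % of its charge left at the end: with that agent held at its charge teal ends at 24.3 %, and left until 20.0 min it stands at 1.02 %.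

The runs are simulated from invented constants.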